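**Retrosynthetic overview** (tetrahydrofuran numbering: O1, C2 bearing the trimethoxyphenyl ring, C3 bearing CH2OH, C4 bearing the aroyl group, C5 = CH2)

1. Magnone B (16) ⇒ 3,4-dimethoxyphenyllithium + cis-fused furofuranone 12: the C3 CH2OH and the C4 carbonyl are tied up as a temporary γ-lactone, which locks the epimerisable 3,4-cis relationship and is opened in the last step.
2. 12 ⇒ formaldehyde + aryl-cyclopropane-fused lactone 9, by a formal (3+2) cycloaddition that inserts C5–O1 into the C2–C4 bond of the cyclopropane; this closes the tetrahydrofuran, the last ring made.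
3. Enabling feature: C2 is benzylic to the 3,4,5-trimethoxyphenyl ring (cation-stabilising donor) and C4 is α to a carbonyl (acceptor), 1,3-related through C3; C2–C3–C4 is therefore a latent donor–acceptor cyclopropane and C5–O1 a latent formaldehyde.
4. 9 ⇒ (Z)-allylic diazoacetate 8 by enantioselective intramolecular cyclopropanation (sets C3, closes cyclopropane and lactone together) ⇒ Z-allylic alcohol 4 ⇒ aryl iodide 1 + propargyl alcohol 2.
5. Ring order: aryl rings purchased; cyclopropane and γ-lactone (step 5, both temporary); tetrahydrofuran (step 6); lactone opened (step 7).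

Key step: step 6

Remark: the sense of induction in step 5 is assigned by analogy with simple Z-allylic diazoacetates and this catalyst family; if the antipode formed, the mirror-image catalyst Rh2(5S-MEPY)4 would be used.

**Route**

Step 1
Reactants: 1 5-iodo-1,2,3-trimethoxybenzene; 2 prop-2-yn-1-ol
Product: 3 3-(3,4,5-trimethoxyphenyl)prop-2-yn-1-ol
Conditions: PdCl2(PPh3)2 (2 mol %), CuI (4 mol %), Et3N, THF, rt
Reagents that add atoms: none
Why: Sonogashira coupling of an electron-rich aryl iodide with a terminal alkyne is reliable and tolerates the free propargylic alcohol; no stereocentre is formed.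

Step 2
Reactants: 3 3-(3,4,5-trimethoxyphenyl)prop-2-yn-1-ol
Product: 4 (Z)-3-(3,4,5-trimethoxyphenyl)prop-2-en-1-ol
Conditions: H2 (1 atm), Pd/CaCO3 poisoned with Pb(OAc)2 (Lindlar catalyst), quinoline, EtOAc, rt
Reagents that add atoms: none
Why: Partial hydrogenation of the alkyne on lead-poisoned palladium (Lindlar reduction) adds both hydrogens to one face and should stop at the Z-alkene, quinoline suppressing over-reduction and Z/E isomerisation.

Step 3
Reactants: 4 (Z)-3-(3,4,5-trimethoxyphenyl)prop-2-en-1-ol; 5 bromoacetyl bromide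
Product: 6 (Z)-3-(3,4,5-trimethoxyphenyl)prop-2-enyl bromoacetate
Conditions: NaHCO3, MeCN, 0 °C
Reagents that add atoms: none
Why: O-acylation (nucleophilic acyl substitution) of the primary allylic alcohol by the acid bromide, with NaHCO3 scavenging HBr so that the Z-allylic system is neither isomerised nor substituted.

Step 4
Reactants: 6 (Z)-3-(3,4,5-trimethoxyphenyl)prop-2-enyl bromoacetate
Product: 8 (Z)-3-(3,4,5-trimethoxyphenyl)prop-2-enyl diazoacetate, via N-alkylated N,N'-ditosylhydrazine 7 (not isolated)
Conditions: TsNHNHTs, DBU, THF, 0 °C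
Reagents that add atoms: N,N'-ditosylhydrazine, Cc1ccc(cc1)S(=O)(=O)NNS(=O)(=O)c1ccc(C)cc1
Why: The ditosylhydrazine anion is N-alkylated by the α-bromo ester to give 7, which loses two sulfinate ions under DBU (Bamford–Stevens-type elimination) to furnish the diazoacetate at 0 °C without touching the Z-allyl ester.

Step 5
Reactants: 8 (Z)-3-(3,4,5-trimethoxyphenyl)prop-2-enyl diazoacetate
Product: 9 (1S,5R,6S)-6-(3,4,5-trimethoxyphenyl)-3-oxabicyclo[3.1.0]hexan-2-one (endo-aryl, all-cis)
Conditions: Rh2(5R-MEPY)4 (1 mol %; dirhodium tetrakis[methyl (5R)-2-oxopyrrolidine-5-carboxylate]), CH2Cl2, reflux, slow addition of 8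
Reagents that add atoms: none
Why: Intramolecular cyclopropanation by a chiral dirhodium carboxamidate carbene is stereospecific in the alkene (the Z-alkene gives the all-cis, endo-aryl bicycle) and the catalyst differentiates the alkene faces, so C1, C5 and C6 are set together by catalyst control; C5 becomes C3 of the target.

Step 6
Reactants: 9 (1S,5R,6S)-6-(3,4,5-trimethoxyphenyl)-3-oxabicyclo[3.1.0]hexan-2-one; 10 formaldehyde (used as paraformaldehyde)
Product: 12 (1R,5R,6S)-6-(3,4,5-trimethoxyphenyl)-3,7-dioxabicyclo[3.3.0]octan-2-one, via oxocarbenium silyl ketene acetal 11 (not isolated)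
Conditions: (CH2O)n (3 equiv), Me3SiOTf (20 mol %), CH2Cl2, −40 to 0 °C
Reagents that add atoms: none
Why: Proposed new method: silylation of the lactone carbonyl by Me3SiOTf polarises the cyclopropane bond C1–C6 of 9 (acceptor carbon to aryl-bearing donor carbon, the bond lying nearly parallel to the carbonyl π system of the bicyclo[3.1.0] frame), formaldehyde oxygen opens it at the benzylic carbon with inversion to give the O-methylene oxocarbenium ion tethered to a silyl ketene acetal (11), and the ketene acetal carbon closes onto the oxocarbenium carbon with release of the silyl cation for turnover, so that the net result is a formal (3+2) cycloaddition inserting C5 and O1 as CH2=O between C2 and C4. The closest known reaction type is the Lewis-acid-catalysed (3+2) annulation of aldehydes with 2-arylcyclopropane-1,1-diesters, including γ-lactone-fused cyclopropanes that carry a second ester; the extension proposed is to a single lactone acceptor and to formaldehyde as the 2π partner. The tetrahydrofuran is closed in a 5-(enolexo)-endo-trig Mukaiyama-aldol-type C–C bond formation, the same closure mode as in the diester annulations. C3 (C5 of 9) is never broken and anchors the absolute configuration; C4 is re-formed from the planar ketene acetal but can only bond on the face that gives the cis-fused 5,5-bicycle; C2 is set by inversion of the endo-aryl centre, which places the aryl group on the convex face, trans to C3. The step needs cleavage of C1–C6 rather than C1–C5 and the exo-aryl diastereomer: the first is secured by benzylic stabilisation at C6 by the trimethoxyphenyl ring, the second by the Z-derived endo configuration of 9 and, if the opening drifts towards a free benzylic cation, by Lewis-acid equilibration at C2 to the more stable exo-aryl epimer, so both pathways converge on 12.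

Step 7
Reactants: 12 (1R,5R,6S)-6-(3,4,5-trimethoxyphenyl)-3,7-dioxabicyclo[3.3.0]octan-2-one; 13 4-bromo-1,2-dimethoxybenzene
Product: 16 magnone B, via 3,4-dimethoxyphenyllithium 14 (not isolated), via lithium lactolate 15 (not isolated)
Conditions: 13, n-BuLi, THF, −78 °C; then 12, THF, −78 °C; AcOH quench at −78 °C
Reagents that add atoms: none
Why: Nucleophilic acyl substitution of the γ-lactone by an aryllithium (from bromine–lithium exchange) should stop at the cyclic lithium lactolate 15 at −78 °C, and cold acidic quench gives the hemiketal, which is expected to open to the conjugated aryl ketone and the primary alcohol; no stereocentre is formed and C4 keeps its configuration because the ketone is only released on near-neutral work-up.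

**Compound list**

1 | 5-iodo-1,2,3-trimethoxybenzene | COc1cc(I)cc(OC)c1OC | starting material
2 | prop-2-yn-1-ol | OCC#C | starting material
3 | 3-(3,4,5-trimethoxyphenyl)prop-2-yn-1-ol | COc1cc(C#CCO)cc(OC)c1OC | intermediate
4 | (Z)-3-(3,4,5-trimethoxyphenyl)prop-2-en-1-ol | COc1cc(/C=C\CO)cc(OC)c1OC | intermediate
5 | bromoacetyl bromide | BrCC(Br)=O | starting material
6 | (Z)-3-(3,4,5-trimethoxyphenyl)prop-2-enyl bromoacetate | COc1cc(/C=C\COC(=O)CBr)cc(OC)c1OC | intermediate
7 | N-alkylated N,N'-ditosylhydrazine (formed in situ) | COc1cc(/C=C\COC(=O)CN(NS(=O)(=O)c2ccc(C)cc2)S(=O)(=O)c2ccc(C)cc2)cc(OC)c1OC | intermediate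
8 | (Z)-3-(3,4,5-trimethoxyphenyl)prop-2-enyl diazoacetate | COc1cc(/C=C\COC(=O)C=[N+]=[N-])cc(OC)c1OC | intermediate
9 | (1S,5R,6S)-6-(3,4,5-trimethoxyphenyl)-3-oxabicyclo[3.1.0]hexan-2-one | O=C1[C@H]2[C@@H](c3cc(OC)c(OC)c(OC)c3)[C@H]2CO1 | intermediate
10 | formaldehyde (used as paraformaldehyde) | C=O | starting material
11 | O-methylene oxocarbenium ion tethered to a silyl ketene acetal, triflate salt (formed in situ) | C=[O+][C@H](c1cc(OC)c(OC)c(OC)c1)[C@H]1COC(O[Si](C)(C)C)=C1.[O-]S(=O)(=O)C(F)(F)F | intermediate
12 | (1R,5R,6S)-6-(3,4,5-trimethoxyphenyl)-3,7-dioxabicyclo[3.3.0]octan-2-one | O=C1[C@H]2CO[C@H](c3cc(OC)c(OC)c(OC)c3)[C@H]2CO1 | intermediate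
13 | 4-bromo-1,2-dimethoxybenzene | COc1ccc(Br)cc1OC | starting material
14 | 3,4-dimethoxyphenyllithium (formed in situ) | COc1ccc([Li])cc1OC | intermediate
15 | lithium lactolate, tetrahedral adduct of 14 and 12 (formed in situ) | [Li+].[O-]C1(c2ccc(OC)c(OC)c2)[C@H]2CO[C@H](c3cc(OC)c(OC)c(OC)c3)[C@H]2CO1 | intermediate
16 | magnone B, (3,4-dimethoxyphenyl)[(2S,3R,4R)-3-(hydroxymethyl)-2-(3,4,5-trimethoxyphenyl)tetrahydrofuran-4-yl]methanone | COc1ccc(C(=O)[C@H]2CO[C@H](c3cc(OC)c(OC)c(OC)c3)[C@H]2CO)cc1OC | target

**Step count**

Total steps: 7. Longest linear sequence: 7 steps (from 1; compounds 2, 5, 10 and 13 enter as purchased materials).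

**Steps most likely to fail**

1. Step 6 (proposed new method). The single lactone acceptor may not polarise the cyclopropane enough for ring opening. If a free benzylic cation forms, it may lose a proton (E1) instead of being captured. Formaldehyde may also oligomerise into the oxocarbenium ion or hydroxymethylate the electron-rich arene. Fallback (known chemistry; sets out from 4, comes back at 12): the cyclopropane is given the second acceptor used by the established annulation. Alcohol 4 is acylated with methyl 3-chloro-3-oxopropanoate (pyridine, CH2Cl2, 0 °C) to methyl (Z)-3-(3,4,5-trimethoxyphenyl)prop-2-enyl malonate F1. Diazo transfer (4-acetamidobenzenesulfonyl azide, Et3N, MeCN) should give methyl (Z)-3-(3,4,5-trimethoxyphenyl)prop-2-enyl diazomalonate F2. Intramolecular cyclopropanation with CuOTf and a chiral bis(oxazoline) ligand (ClCH2CH2Cl, 60 °C) should give methyl (1S,5R,6R)-2-oxo-6-(3,4,5-trimethoxyphenyl)-3-oxabicyclo[3.1.0]hexane-1-carboxylate F3; enantioselectivity in this substrate class is usually lower than in step 5, so enrichment by crystallisation may be needed. F3 and (CH2O)n under Sc(OTf)3 or Sn(OTf)2 catalysis should undergo the malonate-type (3+2) annulation to the angular ester methyl (1R,5R,6S)-2-oxo-6-(3,4,5-trimethoxyphenyl)-3,7-dioxabicyclo[3.3.0]octane-1-carboxylate F4. Krapcho demethoxycarbonylation (LiCl, wet DMSO, 140 °C) then removes the extra ester, and protonation of the bridgehead enolate can only return the cis-fused lactone 12.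

2. Step 7. Premature collapse of the lactolate would release the ketone to a second aryllithium addition. The aryllithium may also enolise the lactone instead of adding, and C4 may epimerise if the work-up turns basic. Fallback (sets out from 12, comes back at 16): the ketone oxidation level is reached after, not during, the C–C bond formation. 12 is reduced with i-Bu2AlH (CH2Cl2, −78 °C) to the lactol 6-(3,4,5-trimethoxyphenyl)-3,7-dioxabicyclo[3.3.0]octan-2-ol F5. Excess 14, generated as in step 7 (THF, −78 to 0 °C), adds once to its open hydroxy-aldehyde form to give the diol (3,4-dimethoxyphenyl)[(2S,3R,4R)-3-(hydroxymethyl)-2-(3,4,5-trimethoxyphenyl)tetrahydrofuran-4-yl]methanol F6, as a carbinol epimer mixture that does not matter. Activated MnO2 (CH2Cl2, rt) should then oxidise the electron-rich secondary benzylic alcohol selectively over the primary alcohol to give 16 under neutral conditions.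

3. Step 5. The catalyst may discriminate the alkene faces of the aryl-substituted Z-alkene insufficiently. The carbene may also dimerise or attack the electron-rich arene. Fallback (sets out from 8, comes back at 9): resolution replaces asymmetric catalysis. 8 is cyclised with achiral Rh2(OAc)4 (CH2Cl2, rt, slow addition) to the racemic endo-aryl lactone, that is 9 together with its enantiomer (1R,5S,6R)-6-(3,4,5-trimethoxyphenyl)-3-oxabicyclo[3.1.0]hexan-2-one F7. Aminolysis of the mixture with (S)-1-phenylethylamine and AlMe3 (CH2Cl2, rt) gives the diastereomeric hydroxy amides (1S,2R,3S)-2-(hydroxymethyl)-N-[(S)-1-phenylethyl]-3-(3,4,5-trimethoxyphenyl)cyclopropane-1-carboxamide F8 (from 9) and (1R,2S,3R)-2-(hydroxymethyl)-N-[(S)-1-phenylethyl]-3-(3,4,5-trimethoxyphenyl)cyclopropane-1-carboxamide F9 (from F7), separable by chromatography or crystallisation. Warming F8 with TsOH in toluene should relactonise it through the cis hydroxymethyl group to 9 and release the amine.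

**Further compounds**

F1 | step 6 | methyl (Z)-3-(3,4,5-trimethoxyphenyl)prop-2-enyl malonate | COC(=O)CC(=O)OC/C=C\c1cc(OC)c(OC)c(OC)c1
F2 | step 6 | methyl (Z)-3-(3,4,5-trimethoxyphenyl)prop-2-enyl diazomalonate | COC(=O)C(=[N+]=[N-])C(=O)OC/C=C\c1cc(OC)c(OC)c(OC)c1
F3 | step 6 | methyl (1S,5R,6R)-2-oxo-6-(3,4,5-trimethoxyphenyl)-3-oxabicyclo[3.1.0]hexane-1-carboxylate | O=C1[C@@]2(C(=O)OC)[C@@H](c3cc(OC)c(OC)c(OC)c3)[C@H]2CO1
F4 | step 6 | methyl (1R,5R,6S)-2-oxo-6-(3,4,5-trimethoxyphenyl)-3,7-dioxabicyclo[3.3.0]octane-1-carboxylate | O=C1[C@@]2(C(=O)OC)CO[C@H](c3cc(OC)c(OC)c(OC)c3)[C@H]2CO1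
F5 | step 7 | (1R,5R,6S)-6-(3,4,5-trimethoxyphenyl)-3,7-dioxabicyclo[3.3.0]octan-2-ol (lactol, anomeric mixture) | OC1[C@H]2CO[C@H](c3cc(OC)c(OC)c(OC)c3)[C@H]2CO1
F6 | step 7 | (3,4-dimethoxyphenyl)[(2S,3R,4R)-3-(hydroxymethyl)-2-(3,4,5-trimethoxyphenyl)tetrahydrofuran-4-yl]methanol (carbinol epimers) | COc1ccc(C(O)[C@H]2CO[C@H](c3cc(OC)c(OC)c(OC)c3)[C@H]2CO)cc1OC
F7 | step 5 | (1R,5S,6R)-6-(3,4,5-trimethoxyphenyl)-3-oxabicyclo[3.1.0]hexan-2-one | O=C1[C@@H]2[C@H](c3cc(OC)c(OC)c(OC)c3)[C@@H]2CO1
F8 | step 5 | (1S,2R,3S)-2-(hydroxymethyl)-N-[(S)-1-phenylethyl]-3-(3,4,5-trimethoxyphenyl)cyclopropane-1-carboxamide | O=C(N[C@@H](C)c1ccccc1)[C@H]1[C@@H](c2cc(OC)c(OC)c(OC)c2)[C@H]1CO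
F9 | step 5 | (1R,2S,3R)-2-(hydroxymethyl)-N-[(S)-1-phenylethyl]-3-(3,4,5-trimethoxyphenyl)cyclopropane-1-carboxamide | O=C(N[C@@H](C)c1ccccc1)[C@@H]1[C@H](c2cc(OC)c(OC)c(OC)c2)[C@@H]1CO
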